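The data are calculated for an exercise, and the scatter is random.

The constants are hidden, so I work from the proposed steps and from the elm run, which is this very flask followed up to 2.50 h.

- elm: starting material 2 mM; free catalyst 66 µM; added ligand 0.25 mM; the very flask that is asked about, followed so far
- flask: starting material 2.0 mM; free catalyst 66 µM; added ligand 0.25 mM; time 5.0 h

- elm (time / h: isomer of the product / %, target / %, starting material / %): 0.333: 39.0, 47.9, 12.4; 0.667: 47.5, 41.2, 11.1; 1.00: 51.2, 38.9, 10.7; 1.33: 53.1, 37.2, 10.2; 2.00: 55.8, 35.0, 9.5; 2.50: 57.0, 35.0, 9.3

(standard deviation of a reading: 0.3 percentage points)

- share of isomer of the product in isomer of the product plus target at 5.0 s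
- share of isomer of the product in isomer of the product plus target at 5.0 h

- what may be going on: starting material + free catalyst <-> target + free catalyst; 2 free catalyst -> spent catalyst; free catalyst + added ligand <-> idle complex; target + free catalyst <-> isomer of the product + free catalyst

Where does the share of isomer of the product in isomer plus target stop? I read it at 0.333 h, 0.667 h and 1.33 h, each time twice the one before, and twice again for the last. The shares are 44.9%, 53.6% and 58.8%. The second rise over the first gives 0.606. I call this the shrink per doubling, the factor by which, as I assume, the share's distance from its plateau in this flask falls when time doubles. Summing the further rises puts the plateau at 66.9%, a reading with the scatter of the readings.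

What stands at the asked time? The last reading gives 62.0% at 2.50 h, and 5.0 h is twice that time. So the gap of 4.9 percentage points shrinks once, and I commit to 63.9%. The early time 5.0 s lies far before the first reading, so my shrink gives no number there.

The forecast gives 1% and 65.5%, above mine at the late time. Its ground: “the first step is near equilibrium and the second is slow”.

The flask gives 1.03% and 64.2%.

    starting material + free catalyst ⇌ target + free catalyst, rate k1*[starting material]*[free catalyst] forward; the back reaction follows from the equilibrium constant (K = 3.75, k = 4100 /M/s)
    2 free catalyst → spent catalyst (k = 130 /M/s)
    free catalyst + added ligand ⇌ idle complex (K = 8260 /M, k = 269 /M/s)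
    target + free catalyst ⇌ isomer of the product + free catalyst, rate k4*[free catalyst]*[target] forward; the back reaction follows from the equilibrium constant (K = 2.00, k = 61.6 /M/s)

This flask stands 0.30 points above my figure. For the neighbour flask I count c(free catalyst) times time as the clock, as a loss of free catalyst in pairs suggests. That neighbour is charged with 0.11 mM of free catalyst and the same added ligand, so it stands 0.737 doublings beyond this flask. The shrink then gives 65.0%, and the neighbour flask shows 65.0%.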